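**Retrosynthetic overview**

1. The target is (−)-epicatechin 3-O-gallate-(4β→8)-(−)-epicatechin 3-O-gallate-(4β→6)-(+)-catechin. The last step is one hydrogenolysis that removes eighteen benzyl ethers and a C8–Br cap from the protected trimer.
2. Both interflavan C4–aryl bonds are traced back to one C4–O bond, the 4β-(2-ethoxyethoxy) ether of hepta-O-benzyl-ECG. It is ionised twice: first onto C6 of 8-bromo-tetra-O-benzylcatechin (bromine blocks C8), then onto C8 of the resulting dimer.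
3. Key disconnection: that C4–O bond, made from the C4–H bond of hepta-O-benzyl-ECG by a galloyl-assisted oxidative C–H etherification (the new step).
4. Hepta-O-benzyl-ECG comes from (−)-epicatechin by phenol benzylation and Steglich esterification with 3,4,5-tris(benzyloxy)benzoic acid.
5. Rings: no ring of the target is built. The three chroman rings, the arenes and six of the eight stereocenters are bought; the only ring formed is the transient C3/C4 dioxolenium that steers both 4β centres. Units are joined lower → middle → upper.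

Assumption: (−)-epicatechin, (+)-catechin and 3,4,5-tris(benzyloxy)benzoic acid are taken as commercial starting materials. "4β" means the C4 substituent is trans to the 3-O-galloyl group and to ring B (2,3-cis-3,4-trans).

**Route**

Step 1
Reactants: 1 (−)-epicatechin
Product: 2 5,7,3',4'-tetra-O-benzyl-(−)-epicatechin (2R,3R; free 3-OH)
Conditions: BnBr (4.4 equiv), K2CO3 (5 equiv), DMF, 0 °C → rt, Ar
Reagents that add atoms: benzyl bromide, BrCc1ccccc1
Why: Williamson ether synthesis, chemoselective for the four phenols over the far less acidic secondary 3-OH with the weak base K2CO3; no stereocenter is touched.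

Step 2
Reactants: 2 5,7,3',4'-tetra-O-benzyl-(−)-epicatechin; 3 3,4,5-tris(benzyloxy)benzoic acid
Product: 4 hepta-O-benzyl-ECG [(2R,3R)-5,7-bis(benzyloxy)-2-[3,4-bis(benzyloxy)phenyl]chroman-3-yl 3,4,5-tris(benzyloxy)benzoate]
Conditions: DCC (1.5 equiv), 4-(dimethylamino)pyridine (0.3 equiv), CH2Cl2, 0 °C → rt
Reagents that add atoms: none
Why: Steglich esterification; the DCC-activated acid is transferred to the 3-OH through the acylpyridinium, and the C3–O bond is not broken, so C3 keeps its configuration.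

Step 3
Reactants: 4 hepta-O-benzyl-ECG
Product: 6 4β-(2-ethoxyethoxy)-hepta-O-benzyl-ECG (2,3-cis-3,4-trans; C4 is S), via galloyl-bridged dioxolenium cation 5 (not isolated)
Conditions: DDQ (2,3-dichloro-5,6-dicyano-1,4-benzoquinone, 1.5–2.0 equiv), EtOCH2CH2OH (10 equiv), 4 Å molecular sieves, CH2Cl2, 0 °C → rt
Reagents that add atoms: 2-ethoxyethanol, CCOCCO
Why: Proposed new method: oxidative benzylic C–H etherification of a 3-O-galloyl flavan with acyloxy participation. DDQ, held as a charge-transfer complex on the trioxygenated ring A, abstracts hydride from C4, the only site that gives a 2,4,6-trialkoxybenzylic cation. The ester carbonyl closes onto the face cis to O3 to give dioxolenium 5; this is the new C4–O bond, and it blocks elimination to the flav-3-ene and over-oxidation. 2-Ethoxyethanol then opens 5 at C4 from the opposite face only, so the C4–O bond of 6 is set 3,4-trans (4β); any orthoester from attack at the dioxolenium carbon reverts under the acidity of the reduced quinone. The closest known reactions are the DDQ-mediated C4 alkoxylation of tetra-O-benzyl flavan-3-ols with a free or silylated 3-OH and 1,2-trans glycosylation through acyloxonium ions; it has not been shown on a 3-O-galloylated flavan, where the ester itself makes the first C–O bond.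

Step 4
Reactants: 7 (+)-catechin
Product: 8 5,7,3',4'-tetra-O-benzyl-(+)-catechin (2R,3S; free 3-OH)
Conditions: BnBr (4.4 equiv), K2CO3 (5 equiv), DMF, 0 °C → rt, Ar
Reagents that add atoms: benzyl bromide, BrCc1ccccc1
Why: Williamson ether synthesis, chemoselective for the four phenols over the secondary 3-OH; no stereocenter is involved and the 3-OH that is free in the target stays free.

Step 5
Reactants: 8 5,7,3',4'-tetra-O-benzyl-(+)-catechin
Product: 9 8-bromo-5,7,3',4'-tetra-O-benzyl-(+)-catechin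
Conditions: NBS (1.0 equiv), CH2Cl2, −78 °C → rt
Reagents that add atoms: N-bromosuccinimide, O=C1CCC(=O)N1Br
Why: Electrophilic aromatic substitution; C8 (ortho to O1 and O7, para to O5) is the most nucleophilic and least hindered position of ring A, so one equivalent of NBS gives the 8-bromide that caps C8 for the later 4→6 coupling; no stereocenter is involved.

Step 6
Reactants: 6 4β-(2-ethoxyethoxy)-hepta-O-benzyl-ECG; 9 8-bromo-5,7,3',4'-tetra-O-benzyl-(+)-catechin
Product: 10 hepta-O-benzyl-ECG-(4β→6)-8-bromo-5,7,3',4'-tetra-O-benzyl-(+)-catechin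
Conditions: 9 (4 equiv), Me3SiOSO2CF3 (0.3 equiv), CH2Cl2, −40 °C, slow addition of 6 over 2 h; then Et3N; excess 9 recovered
Reagents that add atoms: none
Why: Lewis-acid-catalysed Friedel–Crafts-type SN1 arylation (flavanylation); Me3SiOSO2CF3 ionises the chelating 2-ethoxyethoxy group with the same anchimeric assistance by the 3-O-galloyl carbonyl described for cation 5 in step 3. The bromine cap leaves C6 as the only free ring A position of 9, and the arene attacks C4 on the face opposite the participating ester, setting the new C4 stereocenter 3,4-trans (4β). Excess 9 and slow addition of 6 suppress self-condensation of 6 through its own C8, and any O-alkylation of the free 3-OH of 9 re-ionises under the conditions.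

Step 7
Reactants: 6 4β-(2-ethoxyethoxy)-hepta-O-benzyl-ECG; 10 hepta-O-benzyl-ECG-(4β→6)-8-bromo-5,7,3',4'-tetra-O-benzyl-(+)-catechin
Product: 11 octadeca-O-benzyl 8-bromo trimer [hepta-O-benzyl-ECG-(4β→8)-hepta-O-benzyl-ECG-(4β→6)-8-bromo-tetra-O-benzyl-(+)-catechin]
Conditions: 10 (2.5 equiv), Me3SiOSO2CF3 (0.3 equiv), CH2Cl2, −78 → −40 °C, slow addition of 6; then Et3N; excess 10 recovered
Reagents that add atoms: none
Why: The same Friedel–Crafts-type flavanylation with galloyl participation. The lower unit of 10 has no free ring A carbon (C6 substituted, C8 brominated), so reaction occurs on ring A of the upper unit, at C8 (flanked by O1 and one OBn) in preference to C6 (between two OBn groups and crowded by the C4 aryl). Attack anti to the participating ester sets the second C4 stereocenter 3,4-trans (4β).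

Step 8
Reactants: 11 octadeca-O-benzyl 8-bromo trimer
Product: 12 (−)-epicatechin 3-O-gallate-(4β→8)-(−)-epicatechin 3-O-gallate-(4β→6)-(+)-catechin (CNP0154615.1)
Conditions: H2 (1 atm), Pd(OH)2/C, Et3N (1.1 equiv), THF/MeOH/H2O (20:1:1), rt; filtration under Ar, Sephadex LH-20, lyophilisation
Reagents that add atoms: none
Why: Catalytic hydrogenolysis of all eighteen benzyl ethers with concurrent hydrodebromination of the aryl C8–Br bond; Et3N traps HBr so the acid-labile interflavan bonds are safe, and the aryl esters, the diarylmethine C4–C bonds and all eight stereocenters are inert to H2 over Pd(OH)2/C.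

**Compound list**

1 | (−)-epicatechin (2R,3R) | O[C@@H]1Cc2c(O)cc(O)cc2O[C@@H]1c1ccc(O)c(O)c1 | starting material

2 | 5,7,3',4'-tetra-O-benzyl-(−)-epicatechin (2R,3R; free 3-OH) | O[C@@H]1Cc2c(OCc4ccccc4)cc(OCc4ccccc4)cc2O[C@@H]1c1ccc(OCc4ccccc4)c(OCc4ccccc4)c1 | intermediate

3 | 3,4,5-tris(benzyloxy)benzoic acid | OC(=O)c1cc(OCc2ccccc2)c(OCc2ccccc2)c(OCc2ccccc2)c1 | starting material

4 | hepta-O-benzyl-ECG (2R,3R; all seven phenols benzylated) | O=C(O[C@@H]1Cc2c(OCc4ccccc4)cc(OCc4ccccc4)cc2O[C@@H]1c1ccc(OCc4ccccc4)c(OCc4ccccc4)c1)c1cc(OCc4ccccc4)c(OCc4ccccc4)c(OCc4ccccc4)c1 | intermediate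

5 | galloyl-bridged dioxolenium cation (C4 cation of 4 closed by the ester carbonyl oxygen on the face cis to O3; cis-fused 2-[3,4,5-tris(benzyloxy)phenyl]-1,3-dioxolan-2-ylium across C3–C4) | O1[C@@H]2[C@H]([O+]=C1c1cc(OCc4ccccc4)c(OCc4ccccc4)c(OCc4ccccc4)c1)c1c(OCc4ccccc4)cc(OCc4ccccc4)cc1O[C@@H]2c1ccc(OCc4ccccc4)c(OCc4ccccc4)c1 | intermediate

6 | 4β-(2-ethoxyethoxy)-hepta-O-benzyl-ECG (2,3-cis-3,4-trans; C4 S) | O=C(O[C@@H]1[C@@H](OCCOCC)c2c(OCc4ccccc4)cc(OCc4ccccc4)cc2O[C@@H]1c1ccc(OCc4ccccc4)c(OCc4ccccc4)c1)c1cc(OCc4ccccc4)c(OCc4ccccc4)c(OCc4ccccc4)c1 | intermediate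

7 | (+)-catechin (2R,3S) | Oc1cc(O)cc2c1C[C@H](O)[C@@H](c1ccc(O)c(O)c1)O2 | starting material

8 | 5,7,3',4'-tetra-O-benzyl-(+)-catechin (free 3-OH) | O(Cc4ccccc4)c1cc(OCc4ccccc4)cc2c1C[C@H](O)[C@@H](c1ccc(OCc4ccccc4)c(OCc4ccccc4)c1)O2 | intermediate

9 | 8-bromo-5,7,3',4'-tetra-O-benzyl-(+)-catechin | O(Cc4ccccc4)c1cc(OCc4ccccc4)c(Br)c2c1C[C@H](O)[C@@H](c1ccc(OCc4ccccc4)c(OCc4ccccc4)c1)O2 | intermediate

10 | hepta-O-benzyl-ECG-(4β→6)-8-bromo-5,7,3',4'-tetra-O-benzyl-(+)-catechin (upper unit 2,3-cis-3,4-trans; lower unit 2R,3S with free 3-OH) | c1c(OCc4ccccc4)cc(OCc4ccccc4)c2c1O[C@H](c1ccc(OCc4ccccc4)c(OCc4ccccc4)c1)[C@H](OC(=O)c1cc(OCc4ccccc4)c(OCc4ccccc4)c(OCc4ccccc4)c1)[C@H]2c1c(OCc4ccccc4)c(Br)c2c(c1OCc4ccccc4)C[C@H](O)[C@@H](c1ccc(OCc4ccccc4)c(OCc4ccccc4)c1)O2 | intermediate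

11 | octadeca-O-benzyl 8-bromo trimer: hepta-O-benzyl-ECG-(4β→8)-hepta-O-benzyl-ECG-(4β→6)-8-bromo-tetra-O-benzyl-(+)-catechin | O=C(O[C@@H]1[C@@H](c2c(OCc4ccccc4)cc(OCc4ccccc4)c3c2O[C@H](c2ccc(OCc4ccccc4)c(OCc4ccccc4)c2)[C@H](OC(=O)c2cc(OCc4ccccc4)c(OCc4ccccc4)c(OCc4ccccc4)c2)[C@H]3c2c(OCc4ccccc4)c(Br)c3c(c2OCc4ccccc4)C[C@H](O)[C@@H](c2ccc(OCc4ccccc4)c(OCc4ccccc4)c2)O3)c2c(OCc4ccccc4)cc(OCc4ccccc4)cc2O[C@@H]1c1ccc(OCc4ccccc4)c(OCc4ccccc4)c1)c1cc(OCc4ccccc4)c(OCc4ccccc4)c(OCc4ccccc4)c1 | intermediate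

12 | (−)-epicatechin 3-O-gallate-(4β→8)-(−)-epicatechin 3-O-gallate-(4β→6)-(+)-catechin, CNP0154615.1 | O=C(O[C@@H]1[C@@H](c2c(O)cc(O)c3c2O[C@H](c2ccc(O)c(O)c2)[C@H](OC(=O)c2cc(O)c(O)c(O)c2)[C@H]3c2c(O)cc3c(c2O)C[C@H](O)[C@@H](c2ccc(O)c(O)c2)O3)c2c(O)cc(O)cc2O[C@@H]1c1ccc(O)c(O)c1)c1cc(O)c(O)c(O)c1 | target

**Step count and risks**

Total steps: 8. Longest linear sequence: 6 (steps 1, 2, 3, 6, 7, 8); the catechin branch (steps 4, 5) joins at step 6.

Steps most likely to fail:

Step 3 (the proposed new step). Risk: the electron-withdrawing 3-O-galloyl group may slow hydride abstraction, or DDQ may attack a benzyl ether or over-oxidise C4. Fallback with known chemistry, setting out from 2 (with 3) and returning at 6: the oxidation is moved to the free alcohol, where it is established, and the ester is put on afterwards. DDQ with 2-ethoxyethanol in CH2Cl2 converts 2 into 4β-(2-ethoxyethoxy)-5,7,3',4'-tetra-O-benzyl-(−)-epicatechin F1. Steglich esterification of F1 with 3 (DCC, 4-(dimethylamino)pyridine, CH2Cl2) gives 6.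

Step 6. Risk: C6 of 9 is a weak, doubly flanked nucleophile, so 6 may self-condense through its free C8 despite excess 9 and slow addition. Fallback setting out from 6 (with 9) and returning at 10: orthogonal halogen caps on both partners. Iodination of 6 with N-iodosuccinimide (CH2Cl2, 0 °C) gives 8-iodo-4β-(2-ethoxyethoxy)-hepta-O-benzyl-ECG F2, which can no longer self-condense. Its coupling with 9 (1.5 equiv, Me3SiOSO2CF3, CH2Cl2, −40 → 0 °C) can then be forced and gives 8-iodo-hepta-O-benzyl-ECG-(4β→6)-8-bromo-5,7,3',4'-tetra-O-benzyl-(+)-catechin F3. Radical hydrodeiodination with (n-C4H9)3SnH (1.1 equiv) and azobisisobutyronitrile in toluene at 80 °C, selective for C–I over C–Br, gives 10.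

Step 7. Risk: the dimer 10 is a hindered nucleophile that must be used in excess, and the trimer can add a further unit of 6 at its own free C8. Fallback setting out from 6 and 10 and returning at 12: the electrophile is capped, at the cost of one extra step. Bromination of 6 with N-bromosuccinimide (1.0 equiv, CH2Cl2, −78 → 0 °C) gives 8-bromo-4β-(2-ethoxyethoxy)-hepta-O-benzyl-ECG F4, which can neither self-condense nor let the product chain on. Coupling of F4 with 10 in near 1:1 ratio (Me3SiOSO2CF3, CH2Cl2, −40 → −20 °C) gives the octadeca-O-benzyl 8,8-dibromo trimer (bromine at C8 of the upper and of the lower unit) F5. Hydrogenolysis of F5 under the conditions of step 8, with 2.2 equiv of Et3N, removes both bromines and all eighteen benzyl groups and gives 12.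

**Further compounds**

F1 | step 3 | 4β-(2-ethoxyethoxy)-5,7,3',4'-tetra-O-benzyl-(−)-epicatechin | O[C@@H]1[C@@H](OCCOCC)c2c(OCc4ccccc4)cc(OCc4ccccc4)cc2O[C@@H]1c1ccc(OCc4ccccc4)c(OCc4ccccc4)c1

F2 | step 6 | 8-iodo-4β-(2-ethoxyethoxy)-hepta-O-benzyl-ECG | O=C(O[C@@H]1[C@@H](OCCOCC)c2c(OCc4ccccc4)cc(OCc4ccccc4)c(I)c2O[C@@H]1c1ccc(OCc4ccccc4)c(OCc4ccccc4)c1)c1cc(OCc4ccccc4)c(OCc4ccccc4)c(OCc4ccccc4)c1

F3 | step 6 | 8-iodo-hepta-O-benzyl-ECG-(4β→6)-8-bromo-5,7,3',4'-tetra-O-benzyl-(+)-catechin | Ic1c(OCc4ccccc4)cc(OCc4ccccc4)c2c1O[C@H](c1ccc(OCc4ccccc4)c(OCc4ccccc4)c1)[C@H](OC(=O)c1cc(OCc4ccccc4)c(OCc4ccccc4)c(OCc4ccccc4)c1)[C@H]2c1c(OCc4ccccc4)c(Br)c2c(c1OCc4ccccc4)C[C@H](O)[C@@H](c1ccc(OCc4ccccc4)c(OCc4ccccc4)c1)O2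

F4 | step 7 | 8-bromo-4β-(2-ethoxyethoxy)-hepta-O-benzyl-ECG | O=C(O[C@@H]1[C@@H](OCCOCC)c2c(OCc4ccccc4)cc(OCc4ccccc4)c(Br)c2O[C@@H]1c1ccc(OCc4ccccc4)c(OCc4ccccc4)c1)c1cc(OCc4ccccc4)c(OCc4ccccc4)c(OCc4ccccc4)c1

F5 | step 7 | octadeca-O-benzyl 8,8-dibromo trimer: 8-bromo-hepta-O-benzyl-ECG-(4β→8)-hepta-O-benzyl-ECG-(4β→6)-8-bromo-tetra-O-benzyl-(+)-catechin | O=C(O[C@@H]1[C@@H](c2c(OCc4ccccc4)cc(OCc4ccccc4)c3c2O[C@H](c2ccc(OCc4ccccc4)c(OCc4ccccc4)c2)[C@H](OC(=O)c2cc(OCc4ccccc4)c(OCc4ccccc4)c(OCc4ccccc4)c2)[C@H]3c2c(OCc4ccccc4)c(Br)c3c(c2OCc4ccccc4)C[C@H](O)[C@@H](c2ccc(OCc4ccccc4)c(OCc4ccccc4)c2)O3)c2c(OCc4ccccc4)cc(OCc4ccccc4)c(Br)c2O[C@@H]1c1ccc(OCc4ccccc4)c(OCc4ccccc4)c1)c1cc(OCc4ccccc4)c(OCc4ccccc4)c(OCc4ccccc4)c1
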